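The plan rests on removing C3 from ring C: what is left (O1, C2, C4, C4a, C8a) is the furan ring of a 2-aryl-3-oxybenzofuran, because C3 is a lone oxygen-bearing carbon between C2 and the C4 carbonyl carbon. The key step puts that carbon back: dibromocarbene adds to the enol ether bond of a 3-silyloxy-2-arylbenzofuran and the cyclopropane opens to the 3-bromoflavone, forming C2–C3, C3–C4 and the pyranone ring in one operation and leaving bromine on C3 as the handle for the 3-methoxy group. The precursor is the TBS enol ether of the tetrabenzylated 2-arylcoumaranone, built from a ring A phenol and a ring B mandelate by Mitsunobu etherification and Friedel–Crafts closure.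

Key step: step 14

Remark: the stereocentres of 14–18 and 21 are formed racemic and are erased at steps 13 and 14; the target is achiral, so no stereocontrol is planned.

**Ring A phenol**

Step 1
Reactants: 1 2,4,6-trihydroxybenzaldehyde
Product: 2 2,4-bis(benzyloxy)-6-hydroxybenzaldehyde
Conditions: BnBr (2.05 equiv), K2CO3, DMF, 0 °C to rt
Reagents that add atoms: benzyl bromide, BrCc1ccccc1
Why: Williamson etherification; the 4-OH and one 2-OH are benzylated, while the remaining OH is tied up in a hydrogen bond to the formyl oxygen and should be left when only two equivalents of halide are used.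

Step 2
Reactants: 2 2,4-bis(benzyloxy)-6-hydroxybenzaldehyde
Product: 3 2,4-bis(benzyloxy)-6-(methoxymethoxy)benzaldehyde
Conditions: NaH, DMF, 0 °C; then MOMCl, 0 °C to rt
Reagents that add atoms: chloromethyl methyl ether, COCCl
Why: Williamson-type alkylation of the sodium phenoxide; NaH breaks the chelate and the aldehyde has no α-hydrogen to interfere.

Step 3
Reactants: 3 2,4-bis(benzyloxy)-6-(methoxymethoxy)benzaldehyde
Product: 5 2,4-bis(benzyloxy)-6-(methoxymethoxy)phenol, via aryl formate 4 (not isolated)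
Conditions: mCPBA, CH2Cl2, 0 °C to rt; aq NaHCO3 wash; then K2CO3 (cat.), MeOH, rt
Reagents that add atoms: mCPBA, OOC(=O)c1cccc(Cl)c1
Why: Baeyer–Villiger (Dakin-type) oxidation; the electron-rich trialkoxyaryl group migrates in the Criegee intermediate to give the formate, which mild methanolysis cleaves, and MOM and benzyl ethers tolerate peracid and carbonate.

Step 4
Reactants: 5 2,4-bis(benzyloxy)-6-(methoxymethoxy)phenol
Product: 6 1,5-bis(benzyloxy)-2-methoxy-3-(methoxymethoxy)benzene
Conditions: MeI, K2CO3, acetone, reflux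
Reagents that add atoms: iodomethane, CI
Why: Williamson methylation of the only free phenol places the future 8-methoxy group on the carbon that carried the formyl group.

Step 5
Reactants: 6 1,5-bis(benzyloxy)-2-methoxy-3-(methoxymethoxy)benzene
Product: 7 3,5-bis(benzyloxy)-2-methoxyphenol
Conditions: conc. HCl (cat.), MeOH–THF, 50 °C
Reagents that add atoms: none
Why: Acid-catalysed acetal exchange removes the MOM group as dimethoxymethane, whereas aryl benzyl and methyl ethers are stable to dilute methanolic acid.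

**Ring B mandelate**

Step 6
Reactants: 8 2,4-dihydroxybenzaldehyde
Product: 9 2,4-bis(benzyloxy)benzaldehyde
Conditions: BnBr (2.3 equiv), K2CO3, DMF, 70 °C
Reagents that add atoms: benzyl bromide, BrCc1ccccc1
Why: Williamson etherification; excess halide and heat also alkylate the chelated 2-OH.

Step 7
Reactants: 9 2,4-bis(benzyloxy)benzaldehyde
Product: 11 2,4-bis(benzyloxy)phenol, via aryl formate 10 (not isolated)
Conditions: mCPBA, CH2Cl2, 0 °C to rt; aq NaHCO3 wash; then K2CO3 (cat.), MeOH, rt
Reagents that add atoms: mCPBA, OOC(=O)c1cccc(Cl)c1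
Why: Baeyer–Villiger (Dakin-type) oxidation; the ortho- and para-alkoxy groups make the aryl group migrate in preference to hydride, and the formate is methanolysed in the same flask.

Step 8
Reactants: 11 2,4-bis(benzyloxy)phenol
Product: 12 2,4-bis(benzyloxy)-1-methoxybenzene
Conditions: MeI, K2CO3, acetone, reflux
Reagents that add atoms: iodomethane, CI
Why: Williamson methylation of the single phenol fixes the future 5'-methoxy group.

Step 9
Reactants: 12 2,4-bis(benzyloxy)-1-methoxybenzene; 13 ethyl glyoxylate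
Product: 14 ethyl 2-[2,4-bis(benzyloxy)-5-methoxyphenyl]-2-hydroxyacetate (racemic)
Conditions: ethyl glyoxylate (2 equiv), SnCl4 (1.1 equiv), CH2Cl2, −78 to −40 °C
Reagents that add atoms: ethyl glyoxylate (compound 13, listed as reactant), CCOC(=O)C=O
Why: Friedel–Crafts hydroxyalkylation; the tin-activated aldehyde should attack C5 of 12, which is para to one benzyloxy group and ortho to the other (C3 is flanked by two benzyloxy groups, C6 is meta to both), while low temperature and chelation of the α-hydroxy ester hold back a second arylation, and the new stereocentre is formed racemic.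

**Union and precursor**

Step 10
Reactants: 7 3,5-bis(benzyloxy)-2-methoxyphenol; 14 ethyl 2-[2,4-bis(benzyloxy)-5-methoxyphenyl]-2-hydroxyacetate
Product: 15 ethyl 2-[2,4-bis(benzyloxy)-5-methoxyphenyl]-2-[3,5-bis(benzyloxy)-2-methoxyphenoxy]acetate (racemic)
Conditions: PPh3, DIAD, THF, 0 °C to rt
Reagents that add atoms: none
Why: Mitsunobu etherification; the phenol (pKa about 10) displaces the activated benzylic oxyphosphonium group of the mandelate, which has no β-hydrogen to eliminate, and the stereocentre stays racemic.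

Step 11
Reactants: 15 ethyl 2-[2,4-bis(benzyloxy)-5-methoxyphenyl]-2-[3,5-bis(benzyloxy)-2-methoxyphenoxy]acetate
Product: 16 2-[2,4-bis(benzyloxy)-5-methoxyphenyl]-2-[3,5-bis(benzyloxy)-2-methoxyphenoxy]acetic acid (racemic)
Conditions: LiOH, THF–H2O, rt; then 1 M HCl to pH 3
Reagents that add atoms: lithium hydroxide, [Li+].[OH-]
Why: Ester saponification by acyl–oxygen cleavage; all ether groups are inert to hydroxide at room temperature.

Step 12
Reactants: 16 2-[2,4-bis(benzyloxy)-5-methoxyphenyl]-2-[3,5-bis(benzyloxy)-2-methoxyphenoxy]acetic acid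
Product: 18 4,6-bis(benzyloxy)-2-[2,4-bis(benzyloxy)-5-methoxyphenyl]-7-methoxy-1-benzofuran-3(2H)-one (racemic), via mixed trifluoroacetic anhydride 17 (not isolated)
Conditions: TFAA (2 equiv), CH2Cl2, 0 °C to rt, argon; aq NaHCO3 quench
Reagents that add atoms: none
Why: Intramolecular Friedel–Crafts acylation through the mixed anhydride; the acyl carbon should attack the only free carbon ortho to the ether oxygen of the phenoxy ring, which is activated by an ortho and a para benzyloxy group, closing the five-membered ring without a strong Lewis acid that could cleave benzyl ethers or generate a free, decarbonylation-prone acylium ion.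

Step 13
Reactants: 18 4,6-bis(benzyloxy)-2-[2,4-bis(benzyloxy)-5-methoxyphenyl]-7-methoxy-1-benzofuran-3(2H)-one
Product: 19 4,6-bis(benzyloxy)-2-[2,4-bis(benzyloxy)-5-methoxyphenyl]-3-(tert-butyldimethylsilyloxy)-7-methoxy-1-benzofuran
Conditions: TBSOTf, Et3N, CH2Cl2, 0 °C (18 used at once, under argon)
Reagents that add atoms: tert-butyldimethylsilyl trifluoromethanesulfonate, CC(C)(C)[Si](C)(C)OS(=O)(=O)C(F)(F)F
Why: Soft enolisation and O-silylation; C2–H is acidified by the carbonyl group, the ring oxygen and the aryl group, and its removal aromatises the furan ring, so the silyl enol ether should form readily and the stereocentre disappears.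

**Key step**

Step 14
Reactants: 19 4,6-bis(benzyloxy)-2-[2,4-bis(benzyloxy)-5-methoxyphenyl]-3-(tert-butyldimethylsilyloxy)-7-methoxy-1-benzofuran; 20 bromoform
Product: 23 5,7-bis(benzyloxy)-2-[2,4-bis(benzyloxy)-5-methoxyphenyl]-3-bromo-8-methoxychromen-4-one, via dibromocyclopropane adduct 21 (not isolated), via silyloxybenzopyrylium bromide 22 (not isolated)
Conditions: CHBr3 (3 equiv), KOtBu (2.5 equiv, added in portions), toluene–hexane, −30 °C to rt, then 40 °C; aq NaHCO3 work-up
Reagents that add atoms: bromoform (compound 20, listed as reactant), BrC(Br)Br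
Why: α-Elimination of HBr from bromoform gives singlet dibromocarbene, an electrophile that should add in a concerted (2+1) step to the C2=C3 bond of 19, the silyl enol ether bond of the furan, to give cyclopropane 21. Ionisation of one C–Br bond with disrotatory electrocyclic opening of the cyclopropyl to the allyl cation cleaves the old C2–C3 fusion bond, since only this mode places the charge on carbons stabilised by O1 and by the silyloxy oxygen, and gives the 3-bromo-4-silyloxybenzopyrylium bromide 22. Loss of the silyl group to bromide or on aqueous work-up then unmasks the C4 carbonyl group of 23. The closest known reactions are the dihalocarbene one-carbon ring expansion of cyclic silyl enol ethers to 2-halo enones and the Ciamician–Dennstedt-type expansion of benzofurans and indoles. Ring C is not closed by a cyclisation but arises by expansion of the furan (three-membered ring formation across C2=C3, then two-electron electrocyclic opening), and no stereocentre remains in the product. The step needs chemoselectivity for C2=C3 over rings A and B and the benzylic C–H bonds, which the far higher nucleophilicity of the silyl enol ether should secure, and the inserted carbon can only end between C2 and the carbonyl carbon.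

**C3 oxygenation and deprotection**

Step 15
Reactants: 23 5,7-bis(benzyloxy)-2-[2,4-bis(benzyloxy)-5-methoxyphenyl]-3-bromo-8-methoxychromen-4-one
Product: 25 5,7-bis(benzyloxy)-2-[2,4-bis(benzyloxy)-5-methoxyphenyl]-3-hydroxy-8-methoxychromen-4-one, via pinacol boronate 24 (not isolated)
Conditions: B2pin2, Pd2(dba)3 (2.5 mol %), XPhos (10 mol %), KOAc, 1,4-dioxane, 90 °C; then 30% H2O2, aq NaOH, THF, 0 °C; aq NH4Cl
Reagents that add atoms: hydrogen peroxide, OO
Why: Miyaura borylation (oxidative addition of zerovalent palladium into the C3–Br bond of the α-bromo enone, transmetalation with acetate-activated diboron, reductive elimination) followed by peroxide oxidation of the C–B bond with 1,2-migration to oxygen; flavonols are known to survive cold alkaline peroxide, the medium of the Algar–Flynn–Oyamada reaction.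

Step 16
Reactants: 25 5,7-bis(benzyloxy)-2-[2,4-bis(benzyloxy)-5-methoxyphenyl]-3-hydroxy-8-methoxychromen-4-one
Product: 26 5,7-bis(benzyloxy)-2-[2,4-bis(benzyloxy)-5-methoxyphenyl]-3,8-dimethoxychromen-4-one
Conditions: MeI, K2CO3, DMF, rt
Reagents that add atoms: iodomethane, CI
Why: Williamson methylation of the acidic 3-OH, the only free hydroxyl group in the molecule.

Step 17
Reactants: 26 5,7-bis(benzyloxy)-2-[2,4-bis(benzyloxy)-5-methoxyphenyl]-3,8-dimethoxychromen-4-one
Product: 27 5,7,2',4'-tetrahydroxy-3,8,5'-trimethoxyflavone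
Conditions: H2 (1 atm), 10% Pd/C, THF–MeOH, rt
Reagents that add atoms: none
Why: Catalytic hydrogenolysis of the four benzyl ethers; the tetrasubstituted vinylogous-ester C2=C3 bond and the three methyl ethers should not be reduced at one atmosphere.

**Compound list**

1 | 2,4,6-trihydroxybenzaldehyde | O=Cc1c(O)cc(O)cc1O | starting material
2 | 2,4-bis(benzyloxy)-6-hydroxybenzaldehyde | O=Cc1c(O)cc(OCc2ccccc2)cc1OCc1ccccc1 | intermediate
3 | 2,4-bis(benzyloxy)-6-(methoxymethoxy)benzaldehyde | O=Cc1c(OCOC)cc(OCc2ccccc2)cc1OCc1ccccc1 | intermediate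
4 | 2,4-bis(benzyloxy)-6-(methoxymethoxy)phenyl formate | O=COc1c(OCOC)cc(OCc2ccccc2)cc1OCc1ccccc1 | intermediate
5 | 2,4-bis(benzyloxy)-6-(methoxymethoxy)phenol | Oc1c(OCOC)cc(OCc2ccccc2)cc1OCc1ccccc1 | intermediate
6 | 1,5-bis(benzyloxy)-2-methoxy-3-(methoxymethoxy)benzene | COc1c(OCOC)cc(OCc2ccccc2)cc1OCc1ccccc1 | intermediate
7 | 3,5-bis(benzyloxy)-2-methoxyphenol | COc1c(O)cc(OCc2ccccc2)cc1OCc1ccccc1 | intermediate
8 | 2,4-dihydroxybenzaldehyde | O=Cc1ccc(O)cc1O | starting material
9 | 2,4-bis(benzyloxy)benzaldehyde | O=Cc1ccc(OCc2ccccc2)cc1OCc1ccccc1 | intermediate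
10 | 2,4-bis(benzyloxy)phenyl formate | O=COc1ccc(OCc2ccccc2)cc1OCc1ccccc1 | intermediate
11 | 2,4-bis(benzyloxy)phenol | Oc1ccc(OCc2ccccc2)cc1OCc1ccccc1 | intermediate
12 | 2,4-bis(benzyloxy)-1-methoxybenzene | COc1ccc(OCc2ccccc2)cc1OCc1ccccc1 | intermediate
13 | ethyl glyoxylate (ethyl 2-oxoacetate) | CCOC(=O)C=O | starting material
14 | ethyl 2-[2,4-bis(benzyloxy)-5-methoxyphenyl]-2-hydroxyacetate (racemic) | CCOC(=O)C(O)c1cc(OC)c(OCc2ccccc2)cc1OCc1ccccc1 | intermediate
15 | ethyl 2-[2,4-bis(benzyloxy)-5-methoxyphenyl]-2-[3,5-bis(benzyloxy)-2-methoxyphenoxy]acetate (racemic) | CCOC(=O)C(Oc1cc(OCc2ccccc2)cc(OCc2ccccc2)c1OC)c1cc(OC)c(OCc2ccccc2)cc1OCc1ccccc1 | intermediate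
16 | 2-[2,4-bis(benzyloxy)-5-methoxyphenyl]-2-[3,5-bis(benzyloxy)-2-methoxyphenoxy]acetic acid (racemic) | OC(=O)C(Oc1cc(OCc2ccccc2)cc(OCc2ccccc2)c1OC)c1cc(OC)c(OCc2ccccc2)cc1OCc1ccccc1 | intermediate
17 | 2-[2,4-bis(benzyloxy)-5-methoxyphenyl]-2-[3,5-bis(benzyloxy)-2-methoxyphenoxy]acetic trifluoroacetic anhydride (racemic) | O=C(OC(=O)C(F)(F)F)C(Oc1cc(OCc2ccccc2)cc(OCc2ccccc2)c1OC)c1cc(OC)c(OCc2ccccc2)cc1OCc1ccccc1 | intermediate
18 | 4,6-bis(benzyloxy)-2-[2,4-bis(benzyloxy)-5-methoxyphenyl]-7-methoxy-1-benzofuran-3(2H)-one (racemic) | COc1cc(C2Oc3c(OC)c(OCc4ccccc4)cc(OCc4ccccc4)c3C2=O)c(OCc2ccccc2)cc1OCc1ccccc1 | intermediate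
19 | 4,6-bis(benzyloxy)-2-[2,4-bis(benzyloxy)-5-methoxyphenyl]-3-(tert-butyldimethylsilyloxy)-7-methoxy-1-benzofuran | COc1cc(-c2oc3c(OC)c(OCc4ccccc4)cc(OCc4ccccc4)c3c2O[Si](C)(C)C(C)(C)C)c(OCc2ccccc2)cc1OCc1ccccc1 | intermediate
20 | bromoform | BrC(Br)Br | starting material
21 | 4,6-bis(benzyloxy)-1,1-dibromo-1a-[2,4-bis(benzyloxy)-5-methoxyphenyl]-6b-(tert-butyldimethylsilyloxy)-3-methoxy-1a,6b-dihydro-1H-cyclopropa[b][1]benzofuran (racemic; ring fusion necessarily cis) | COc1cc(C23Oc4c(OC)c(OCc5ccccc5)cc(OCc5ccccc5)c4C2(O[Si](C)(C)C(C)(C)C)C3(Br)Br)c(OCc2ccccc2)cc1OCc1ccccc1 | intermediate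
22 | 5,7-bis(benzyloxy)-2-[2,4-bis(benzyloxy)-5-methoxyphenyl]-3-bromo-4-(tert-butyldimethylsilyloxy)-8-methoxychromenylium bromide | COc1cc(-c2[o+]c3c(OC)c(OCc4ccccc4)cc(OCc4ccccc4)c3c(O[Si](C)(C)C(C)(C)C)c2Br)c(OCc2ccccc2)cc1OCc1ccccc1.[Br-] | intermediate
23 | 5,7-bis(benzyloxy)-2-[2,4-bis(benzyloxy)-5-methoxyphenyl]-3-bromo-8-methoxychromen-4-one | COc1cc(-c2oc3c(OC)c(OCc4ccccc4)cc(OCc4ccccc4)c3c(=O)c2Br)c(OCc2ccccc2)cc1OCc1ccccc1 | intermediate
24 | 5,7-bis(benzyloxy)-2-[2,4-bis(benzyloxy)-5-methoxyphenyl]-8-methoxy-3-(4,4,5,5-tetramethyl-1,3,2-dioxaborolan-2-yl)chromen-4-one | COc1cc(-c2oc3c(OC)c(OCc4ccccc4)cc(OCc4ccccc4)c3c(=O)c2B2OC(C)(C)C(C)(C)O2)c(OCc2ccccc2)cc1OCc1ccccc1 | intermediate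
25 | 5,7-bis(benzyloxy)-2-[2,4-bis(benzyloxy)-5-methoxyphenyl]-3-hydroxy-8-methoxychromen-4-one | COc1cc(-c2oc3c(OC)c(OCc4ccccc4)cc(OCc4ccccc4)c3c(=O)c2O)c(OCc2ccccc2)cc1OCc1ccccc1 | intermediate
26 | 5,7-bis(benzyloxy)-2-[2,4-bis(benzyloxy)-5-methoxyphenyl]-3,8-dimethoxychromen-4-one | COc1cc(-c2oc3c(OC)c(OCc4ccccc4)cc(OCc4ccccc4)c3c(=O)c2OC)c(OCc2ccccc2)cc1OCc1ccccc1 | intermediate
27 | 5,7,2',4'-tetrahydroxy-3,8,5'-trimethoxyflavone (2-(2,4-dihydroxy-5-methoxyphenyl)-5,7-dihydroxy-3,8-dimethoxychromen-4-one) | COc1cc(-c2oc3c(OC)c(O)cc(O)c3c(=O)c2OC)c(O)cc1O | target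

**Step count and risks**

Total step count: 17. Longest linear sequence: 13 steps (steps 1–5, then 10–17); the ring B branch (steps 6–9) joins at step 10.

Steps most likely to fail:

1. Step 14 (carbene ring expansion). The carbene may add too slowly to the crowded, tetrasubstituted C2=C3 bond. tert-Butoxide may strip the silyl group from the cyclopropane before it ionises, which would leave a ring-retained dibromomethyl ketone. Alkoxide may also attack the product at C2. The fallback gives up the insertion and builds ring C by a Baker–Venkataraman sequence, setting out from 6 and 12 and returning at 26.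
   - Arene 6 would be lithiated between its OMOM and OBn groups (n-BuLi, THF, 0 °C) and acylated with N-methoxy-N-methyl-2-methoxyacetamide to give 1-[4,6-bis(benzyloxy)-3-methoxy-2-(methoxymethoxy)phenyl]-2-methoxyethan-1-one F1.
   - Methanolic HCl would free the phenol to give 1-[4,6-bis(benzyloxy)-2-hydroxy-3-methoxyphenyl]-2-methoxyethan-1-one F2.
   - Arene 12 would undergo Vilsmeier formylation (POCl3, DMF) to 2,4-bis(benzyloxy)-5-methoxybenzaldehyde F3, Pinnick oxidation (NaClO2, NaH2PO4, 2-methyl-2-butene) to 2,4-bis(benzyloxy)-5-methoxybenzoic acid F4, and treatment with oxalyl chloride to 2,4-bis(benzyloxy)-5-methoxybenzoyl chloride F5.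
   - C-Aroylation of the dianion of F2 with F5 (LiN(SiMe3)2, 3 equiv, THF, −78 °C to rt) would give 1-[4,6-bis(benzyloxy)-2-hydroxy-3-methoxyphenyl]-3-[2,4-bis(benzyloxy)-5-methoxyphenyl]-2-methoxypropane-1,3-dione F6.
   - Cyclodehydration (TsOH, toluene, 80 °C) would give 26, ready for step 17.

2. Step 15 (borylation and oxidation). Oxidative addition into the hindered, tetrasubstituted C3–Br bond may be slow, and protodebromination or protodeboronation of the α-boryl enone may outrun C–B formation and oxidation. The fallback sets out from 23 and forms the C3–O bond directly: palladium-catalysed C–O coupling with methanol (Pd2(dba)3, tBuBrettPhos, Cs2CO3, MeOH, toluene, 60–80 °C) would give 26 in one step, bypassing 24 and 25 and step 16; it makes no new compound.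

3. Step 12 (Friedel–Crafts closure). The activated acyl group may lose carbon monoxide to a stabilised benzylic oxocarbenium ion, or trifluoroacetic acid may remove benzyl groups, before the ring closes. The fallback forms the aryl–carbonyl bond with an aryllithium and closes the O1–C2 bond last, setting out from 14 and 6 and returning at 18.
   - Mandelate 14 would be silylated (TBSCl, imidazole, DMF) to ethyl 2-[2,4-bis(benzyloxy)-5-methoxyphenyl]-2-(tert-butyldimethylsilyloxy)acetate F7.
   - Arene 6, lithiated between OMOM and OBn (n-BuLi, THF, 0 °C), would be acylated by F7 at −78 °C to give 1-[4,6-bis(benzyloxy)-3-methoxy-2-(methoxymethoxy)phenyl]-2-[2,4-bis(benzyloxy)-5-methoxyphenyl]-2-(tert-butyldimethylsilyloxy)ethan-1-one F8.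
   - Methanolic HCl would remove the MOM and silyl groups to give 1-[4,6-bis(benzyloxy)-2-hydroxy-3-methoxyphenyl]-2-[2,4-bis(benzyloxy)-5-methoxyphenyl]-2-hydroxyethan-1-one F9.
   - Intramolecular Mitsunobu etherification (PPh3, DIAD, THF) would close the furanone ring to 18, ready for step 13.

Further compounds
F1 | step 14 | 1-[4,6-bis(benzyloxy)-3-methoxy-2-(methoxymethoxy)phenyl]-2-methoxyethan-1-one | COCC(=O)c1c(OCOC)c(OC)c(OCc2ccccc2)cc1OCc1ccccc1
F2 | step 14 | 1-[4,6-bis(benzyloxy)-2-hydroxy-3-methoxyphenyl]-2-methoxyethan-1-one | COCC(=O)c1c(O)c(OC)c(OCc2ccccc2)cc1OCc1ccccc1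
F3 | step 14 | 2,4-bis(benzyloxy)-5-methoxybenzaldehyde | O=Cc1cc(OC)c(OCc2ccccc2)cc1OCc1ccccc1
F4 | step 14 | 2,4-bis(benzyloxy)-5-methoxybenzoic acid | OC(=O)c1cc(OC)c(OCc2ccccc2)cc1OCc1ccccc1
F5 | step 14 | 2,4-bis(benzyloxy)-5-methoxybenzoyl chloride | ClC(=O)c1cc(OC)c(OCc2ccccc2)cc1OCc1ccccc1
F6 | step 14 | 1-[4,6-bis(benzyloxy)-2-hydroxy-3-methoxyphenyl]-3-[2,4-bis(benzyloxy)-5-methoxyphenyl]-2-methoxypropane-1,3-dione | COC(C(=O)c1c(O)c(OC)c(OCc2ccccc2)cc1OCc1ccccc1)C(=O)c1cc(OC)c(OCc2ccccc2)cc1OCc1ccccc1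
F0 | step 15 | none | none
F7 | step 12 | ethyl 2-[2,4-bis(benzyloxy)-5-methoxyphenyl]-2-(tert-butyldimethylsilyloxy)acetate (racemic) | CCOC(=O)C(O[Si](C)(C)C(C)(C)C)c1cc(OC)c(OCc2ccccc2)cc1OCc1ccccc1
F8 | step 12 | 1-[4,6-bis(benzyloxy)-3-methoxy-2-(methoxymethoxy)phenyl]-2-[2,4-bis(benzyloxy)-5-methoxyphenyl]-2-(tert-butyldimethylsilyloxy)ethan-1-one (racemic) | COCOc1c(OC)c(OCc2ccccc2)cc(OCc2ccccc2)c1C(=O)C(O[Si](C)(C)C(C)(C)C)c1cc(OC)c(OCc2ccccc2)cc1OCc1ccccc1
F9 | step 12 | 1-[4,6-bis(benzyloxy)-2-hydroxy-3-methoxyphenyl]-2-[2,4-bis(benzyloxy)-5-methoxyphenyl]-2-hydroxyethan-1-one (racemic) | Oc1c(OC)c(OCc2ccccc2)cc(OCc2ccccc2)c1C(=O)C(O)c1cc(OC)c(OCc2ccccc2)cc1OCc1ccccc1
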